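Ring C of the (2S)-flavanone is cut at the C3–C4 bond. The feature exploited is the C4 carbonyl carbon, which sits between C3 and ring A: written as its silyl enol ether it becomes one terminus of a C3=C4 alkene, so ring-closing olefin metathesis can forge that bond and close ring C in a single operation, away from C2. The precursor is an (S)-1-arylallyl aryl ether that already holds O1 and the C2 stereocentre, set by iridium-catalysed asymmetric allylic etherification, with a 1-(silyloxy)vinyl group ortho to the ether oxygen on ring A. Enol ether hydrolysis and chelation-directed cleavage of the C5 methyl ether then give the target.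

Key step: step 6

Remark: the target is read as (2S)-5-hydroxy-6,7,3',4'-tetramethoxyflavanone; the sense of induction of the iridium ligand in step 4 is assigned by analogy and must be confirmed on the first batch, the antipodal ligand being equally accessible.

Step 1
Reactants: 1 3,4,5-trimethoxyphenol
Product: 3 1-(2-hydroxy-4,5,6-trimethoxyphenyl)ethanone, via difluoroboron chelate 2 (not isolated)
Conditions: AcOH, BF3·OEt2 (3 equiv), 90 °C; then aq. NaOAc, EtOH, 70 °C
Reagents that add atoms: acetic acid, CC(=O)O
Why: Friedel–Crafts C-acylation promoted by boron trifluoride should go to one of the two equivalent carbons ortho to the hydroxyl (the para carbon is blocked), and the ketone is held as its difluoroboron chelate, which prevents a second acylation and is hydrolysed on work-up.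

Step 2
Reactants: 4 methyl (E)-3,4-dimethoxycinnamate
Product: 5 (E)-3-(3,4-dimethoxyphenyl)prop-2-en-1-ol
Conditions: i-Bu2AlH (2.5 equiv), CH2Cl2, −78 → 0 °C; aq. potassium sodium tartrate
Reagents that add atoms: none
Why: 1,2-Reduction of an α,β-unsaturated ester by diisobutylaluminium hydride should give the allylic alcohol with the E-alkene untouched, which a stronger hydride donor such as LiAlH4 would put at risk.

Step 3
Reactants: 5 (E)-3-(3,4-dimethoxyphenyl)prop-2-en-1-ol
Product: 6 (E)-3-(3,4-dimethoxyphenyl)allyl methyl carbonate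
Conditions: ClCO2Me, pyridine, CH2Cl2, 0 °C
Reagents that add atoms: methyl chloroformate, COC(=O)Cl
Why: O-Acylation of a primary alcohol with a chloroformate (carbonate formation) is fast at 0 °C, and pyridine traps the hydrogen chloride so the acid-sensitive cinnamyl system is not ionised.

Step 4
Reactants: 3 1-(2-hydroxy-4,5,6-trimethoxyphenyl)ethanone; 6 (E)-3-(3,4-dimethoxyphenyl)allyl methyl carbonate
Product: 8 (S)-1-{2-[1-(3,4-dimethoxyphenyl)allyloxy]-4,5,6-trimethoxyphenyl}ethanone, via sodium aryloxide 7 (not isolated)
Conditions: 3 (1.5 equiv), NaH, THF, 0 °C; then 6, [Ir(cod)Cl]2 (2 mol %), (S_a,S_c,S_c)-(1,1'-binaphthyl-2,2'-diyl) N,N-bis(1-phenylethyl)phosphoramidite (4 mol %, pre-activated with n-PrNH2), THF, 25 °C; H2O quench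
Reagents that add atoms: none
Why: In this iridium-catalysed asymmetric allylic etherification the cyclometalated iridium–phosphoramidite complex ionises the linear carbonate to an allyliridium intermediate, the aryloxide attacks its aryl-substituted terminus on the face away from the metal to give the branched ether, and the ligand antipode fixes that face and so sets (S) at the future C2 (the (S_a,S_c,S_c) ligand is the one expected to give this sense, by analogy with simpler 1-arylallyl aryl ethers).

Step 5
Reactants: 8 (S)-1-{2-[1-(3,4-dimethoxyphenyl)allyloxy]-4,5,6-trimethoxyphenyl}ethanone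
Product: 10 (S)-tert-butyl{1-[2-(1-(3,4-dimethoxyphenyl)allyloxy)-4,5,6-trimethoxyphenyl]vinyloxy}dimethylsilane, via potassium enolate 9 (not isolated)
Conditions: KN(SiMe3)2 (1.1 equiv), THF, −78 °C; then TBSCl, −78 → −20 °C; Et3N-deactivated silica
Reagents that add atoms: tert-butyldimethylsilyl chloride, CC(C)(C)[Si](C)(C)Cl
Why: Kinetic deprotonation of the methyl ketone, the only site acidic towards a silazide, and O-silylation of the potassium enolate (silyl enol ether formation) should give the 1-arylvinyl silyl ether under non-acidic conditions that cannot ionise the doubly activated allylic ether or touch C2.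

Step 6
Reactants: 10 (S)-tert-butyl{1-[2-(1-(3,4-dimethoxyphenyl)allyloxy)-4,5,6-trimethoxyphenyl]vinyloxy}dimethylsilane
Product: 11 (S)-4-(tert-butyldimethylsilyloxy)-2-(3,4-dimethoxyphenyl)-5,6,7-trimethoxy-2H-chromene
Conditions: second-generation Grubbs catalyst (H2IMes)(PCy3)Cl2Ru=CHPh (5–10 mol %), 1,4-benzoquinone (10 mol %), CH2Cl2 (5 mM), 40 °C, Ar sparge, dark
Reagents that add atoms: none
Why: The ruthenium benzylidene should exchange onto the monosubstituted vinyl group of the allyl ether, the only unhindered alkene, and the new alkylidene then adds across the tethered 1,1-disubstituted silyl enol ether in a (2+2) step; cycloreversion of the ruthenacyclobutane forms C3=C4 and leaves Ru=CH2, which gives up ethylene on the next turnover. The closest known reaction type is ring-closing metathesis of silyl enol ethers onto terminal alkenes, including the nitrogen analogue in which N-allyl-2-(1-silyloxyvinyl)anilines close to 4-silyloxy-1,2-dihydroquinolines. Ring C is closed as a six-membered ring by this intramolecular metathesis, the two reacting carbons being linked through C2, O1, C8a and C4a with both alkenes held ortho on ring A. No stereocentre is formed, and C2, which is not a reacting centre, should be carried through unchanged. The selectivity needed is ring closure over dimerisation, double-bond migration and thermal Claisen rearrangement: high dilution and the ortho arrangement favour the first, benzoquinone intercepts ruthenium hydrides that would move the allyl double bond into conjugation and erase C2, and 40 °C in the dark lies well below what the [3,3] shift or electrocyclic opening of the 2H-chromene requires.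

Step 7
Reactants: 11 (S)-4-(tert-butyldimethylsilyloxy)-2-(3,4-dimethoxyphenyl)-5,6,7-trimethoxy-2H-chromene
Product: 12 (2S)-2-(3,4-dimethoxyphenyl)-5,6,7-trimethoxychroman-4-one
Conditions: crude 11, Bu4NF, AcOH (1:1.2), THF, 0 °C
Reagents that add atoms: none
Why: Fluoride-induced cleavage of the silyl enol ether in the presence of acetic acid should protonate the enolate at C3 as it forms, so the β-aryloxy enolate has no lifetime for E1cB opening of ring C and the C2 configuration is kept.

Step 8
Reactants: 12 (2S)-2-(3,4-dimethoxyphenyl)-5,6,7-trimethoxychroman-4-one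
Product: 14 (2S)-2-(3,4-dimethoxyphenyl)-5-hydroxy-6,7-dimethoxychroman-4-one, via dichloroboron chelate 13 (not isolated)
Conditions: BCl3 (1.5 equiv), CH2Cl2, −78 → 0 °C; then ice-water
Reagents that add atoms: none
Why: In this chelation-controlled Lewis acid ether cleavage BCl3 should bind the C4 carbonyl and the peri C5 methoxy oxygen in a six-membered chelate, chloride then removes that methyl group only, and the four other methyl ethers, which cannot chelate, should survive at low temperature.

Compound list
1 | 3,4,5-trimethoxyphenol | COc1cc(O)cc(OC)c1OC | starting material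
2 | difluoroboron chelate of 1-(2-hydroxy-4,5,6-trimethoxyphenyl)ethanone | CC1=[O+][B-](F)(F)Oc2cc(OC)c(OC)c(OC)c12 | intermediate (not isolated)
3 | 1-(2-hydroxy-4,5,6-trimethoxyphenyl)ethanone | CC(=O)c1c(O)cc(OC)c(OC)c1OC | intermediate
4 | methyl (E)-3,4-dimethoxycinnamate | COC(=O)/C=C/c1ccc(OC)c(OC)c1 | starting material
5 | (E)-3-(3,4-dimethoxyphenyl)prop-2-en-1-ol | OC/C=C/c1ccc(OC)c(OC)c1 | intermediate
6 | (E)-3-(3,4-dimethoxyphenyl)allyl methyl carbonate | COC(=O)OC/C=C/c1ccc(OC)c(OC)c1 | intermediate
7 | sodium 2-acetyl-3,4,5-trimethoxyphenolate | CC(=O)c1c([O-])cc(OC)c(OC)c1OC.[Na+] | intermediate (not isolated)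
8 | (S)-1-{2-[1-(3,4-dimethoxyphenyl)allyloxy]-4,5,6-trimethoxyphenyl}ethanone | C=C[C@H](Oc1cc(OC)c(OC)c(OC)c1C(C)=O)c1ccc(OC)c(OC)c1 | intermediate
9 | potassium enolate of 8 | C=C[C@H](Oc1cc(OC)c(OC)c(OC)c1C(=C)[O-])c1ccc(OC)c(OC)c1.[K+] | intermediate (not isolated)
10 | (S)-tert-butyl{1-[2-(1-(3,4-dimethoxyphenyl)allyloxy)-4,5,6-trimethoxyphenyl]vinyloxy}dimethylsilane | C=C[C@H](Oc1cc(OC)c(OC)c(OC)c1C(=C)O[Si](C)(C)C(C)(C)C)c1ccc(OC)c(OC)c1 | intermediate (key-step precursor)
11 | (S)-4-(tert-butyldimethylsilyloxy)-2-(3,4-dimethoxyphenyl)-5,6,7-trimethoxy-2H-chromene | COc1ccc([C@@H]2C=C(O[Si](C)(C)C(C)(C)C)c3c(cc(OC)c(OC)c3OC)O2)cc1OC | intermediate (key-step product)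
12 | (2S)-2-(3,4-dimethoxyphenyl)-5,6,7-trimethoxychroman-4-one | COc1ccc([C@@H]2CC(=O)c3c(cc(OC)c(OC)c3OC)O2)cc1OC | intermediate
13 | dichloroboron chelate of 14 (boron on the C5 oxygen, bound to the C4 carbonyl) | COc1ccc([C@@H]2CC3=[O+][B-](Cl)(Cl)Oc4c(OC)c(OC)cc(O2)c34)cc1OC | intermediate (not isolated)
14 | (2S)-2-(3,4-dimethoxyphenyl)-5-hydroxy-6,7-dimethoxychroman-4-one | COc1ccc([C@@H]2CC(=O)c3c(cc(OC)c(OC)c3O)O2)cc1OC | target

Total step count: 8.
Longest linear sequence: 7 steps (4 → 5 → 6 → 8 → 10 → 11 → 12 → 14); 6 steps from 1.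

Steps most likely to fail

Step 6. The alkylidene formed at the allyl ether may fail to engage the twisted enol ether, which is flanked on both sides by ortho substituents, so that intermolecular cross-metathesis or hydride-induced double-bond migration outruns ring closure. The fallback gives up metathesis and sets C2 by conjugate addition. It sets out from 3: condensation with Me2NCH(OMe)2 at 100 °C should give the enaminone (E)-3-(dimethylamino)-1-(2-hydroxy-4,5,6-trimethoxyphenyl)prop-2-en-1-one F1, and acid (aq. HCl, CH2Cl2) should close it to 5,6,7-trimethoxy-4H-chromen-4-one F2. Catalytic asymmetric 1,4-addition of (3,4-dimethoxyphenyl)boronic acid to F2 (for example Pd(OCOCF3)2 with the tert-butyl pyridine–oxazoline ligand antipode that gives S, NH4PF6, H2O, ClCH2CH2Cl, 60 °C) should then deliver the flavanone. The route is rejoined at 12.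

Step 4. The chelated, electron-poor aryloxide may attack the allyliridium intermediate slowly while the catalyst re-ionises the electron-rich branched ether, so that regio- and enantiopurity drain towards the linear and racemic ethers. The product is also acid-labile and would be purified on Et3N-deactivated silica. The fallback forms the same C–O bond by Mitsunobu inversion and sets out from 3. Commercial 3,4-dimethoxybenzaldehyde and CH2=CHMgBr (THF, 0 °C) should give rac-1-(3,4-dimethoxyphenyl)prop-2-en-1-ol F3. Lipase resolution (Candida antarctica lipase B, vinyl acetate, hexane) should acetylate one enantiomer to (R)-1-(3,4-dimethoxyphenyl)allyl acetate F4 and leave (S)-1-(3,4-dimethoxyphenyl)prop-2-en-1-ol F5, which is separated. Methanolysis of F4 (K2CO3, MeOH, 0 °C) should give (R)-1-(3,4-dimethoxyphenyl)prop-2-en-1-ol F6. Mitsunobu coupling of F6 with 3 (PPh3, diisopropyl azodicarboxylate, toluene, −20 °C) should proceed with inversion; the low temperature and non-polar solvent are chosen to hold back ionisation and allylic transposition. The route is rejoined at 8.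

Step 8. Lewis-acid-promoted opening of ring C at the C2–O1 bond to the boron-bound chalcone, followed by re-closure, would erode the enantiomeric purity, and a second demethylation at C6 may follow once the C5 borate has formed. The fallback moves the demethylation to a stage before C2 exists and ends with fluoride only. It sets out from 3: BCl3 (CH2Cl2, −78 → 0 °C) should give 1-(2,6-dihydroxy-3,4-dimethoxyphenyl)ethanone F7. The iridium conditions of step 4 with 6 (one equivalent of NaH) should etherify the less hindered hydroxyl, the one flanked by C–H, to give (S)-1-{2-[1-(3,4-dimethoxyphenyl)allyloxy]-6-hydroxy-4,5-dimethoxyphenyl}ethanone F8; this regioselectivity rests on sterics and is the weak point of the fallback. Double silylation (KN(SiMe3)2 2.2 equiv, TBSCl, THF, −78 °C) should give the aryl silyl ether and silyl enol ether (S)-tert-butyl{1-[2-(tert-butyldimethylsilyloxy)-6-(1-(3,4-dimethoxyphenyl)allyloxy)-3,4-dimethoxyphenyl]vinyloxy}dimethylsilane F9. Ring-closing metathesis under the conditions of step 6 should give (S)-4,5-bis(tert-butyldimethylsilyloxy)-2-(3,4-dimethoxyphenyl)-6,7-dimethoxy-2H-chromene F10. Bu4NF/AcOH (THF, 0 °C) should then remove both silyl groups at once. The route is rejoined at 14.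

Further compounds
F1 | step 6 | (E)-3-(dimethylamino)-1-(2-hydroxy-4,5,6-trimethoxyphenyl)prop-2-en-1-one | CN(C)/C=C/C(=O)c1c(O)cc(OC)c(OC)c1OC
F2 | step 6 | 5,6,7-trimethoxy-4H-chromen-4-one | O=c1ccoc2cc(OC)c(OC)c(OC)c12
F3 | step 4 | rac-1-(3,4-dimethoxyphenyl)prop-2-en-1-ol | C=CC(O)c1ccc(OC)c(OC)c1
F4 | step 4 | (R)-1-(3,4-dimethoxyphenyl)allyl acetate | C=C[C@@H](OC(C)=O)c1ccc(OC)c(OC)c1
F5 | step 4 | (S)-1-(3,4-dimethoxyphenyl)prop-2-en-1-ol | C=C[C@H](O)c1ccc(OC)c(OC)c1
F6 | step 4 | (R)-1-(3,4-dimethoxyphenyl)prop-2-en-1-ol | C=C[C@@H](O)c1ccc(OC)c(OC)c1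
F7 | step 8 | 1-(2,6-dihydroxy-3,4-dimethoxyphenyl)ethanone | CC(=O)c1c(O)cc(OC)c(OC)c1O
F8 | step 8 | (S)-1-{2-[1-(3,4-dimethoxyphenyl)allyloxy]-6-hydroxy-4,5-dimethoxyphenyl}ethanone | C=C[C@H](Oc1cc(OC)c(OC)c(O)c1C(C)=O)c1ccc(OC)c(OC)c1
F9 | step 8 | (S)-tert-butyl{1-[2-(tert-butyldimethylsilyloxy)-6-(1-(3,4-dimethoxyphenyl)allyloxy)-3,4-dimethoxyphenyl]vinyloxy}dimethylsilane | C=C[C@H](Oc1cc(OC)c(OC)c(O[Si](C)(C)C(C)(C)C)c1C(=C)O[Si](C)(C)C(C)(C)C)c1ccc(OC)c(OC)c1
F10 | step 8 | (S)-4,5-bis(tert-butyldimethylsilyloxy)-2-(3,4-dimethoxyphenyl)-6,7-dimethoxy-2H-chromene | COc1ccc([C@@H]2C=C(O[Si](C)(C)C(C)(C)C)c3c(cc(OC)c(OC)c3O[Si](C)(C)C(C)(C)C)O2)cc1OC
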